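## Retrosynthetic overview

- Prokinawan 10 is (2S)-eriodictyol carrying an (E)-7-hydroxy-3,7-dimethyloct-2-enyl chain at C6 of ring A. The one strategic cut is the aryl C6–C1′ bond, which gives (2S)-eriodictyol 9 and the allylic diphosphate 8.
- The bond is made last, without protecting groups, by an enzymatic Friedel–Crafts allylation catalysed by an aromatic prenyltransferase. The enabling feature is ring A: a phloroglucinol-type ring (oxygens on C5, C7 and C8a) whose unsubstituted C6 sits between the free C5 and C7 hydroxyls and is strongly nucleophilic. C1′ of the chain is allylic to the C2′=C3′ olefin and ionises readily once it carries diphosphate.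
- Donor 8 comes from geranyl acetate 1 in four steps: distal epoxidation, hydride opening to the tertiary alcohol, allylic chlorination, displacement by diphosphate.
- No ring of the target is built. Rings A, B and C and the C2 stereocentre come intact from commercial 9; the only ring formed is a temporary oxirane (step 1), opened in step 2.

Key step: step 5

Assumption: natural (2S)-(−)-eriodictyol 9 is bought at high enantiomeric purity (to be checked by chiral HPLC before use), and the enzyme is a recombinant NphB-type prenyltransferase chosen from a small panel for turnover with the hydroxylated donor 8.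

## Route

Step 1
Reactants: 1 geranyl acetate [(E)-3,7-dimethylocta-2,6-dien-1-yl acetate]
Product: 2 (E)-6,7-epoxygeranyl acetate [(E)-5-(3,3-dimethyloxiran-2-yl)-3-methylpent-2-en-1-yl acetate], racemic at the oxirane carbon
Conditions: mCPBA (1.05 equiv), NaHCO3, CH2Cl2, 0 °C
Reagents that add atoms: mCPBA (3-chloroperoxybenzoic acid), OOC(=O)c1cccc(Cl)c1
Why: Prilezhaev epoxidation should take the electron-rich distal C6=C7 olefin in preference to the C2=C3 olefin, which is deactivated inductively by the allylic acetate; the oxirane stereocentre forms as a racemate and is erased in step 2.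

Step 2
Reactants: 2 (E)-6,7-epoxygeranyl acetate
Product: 4 (E)-3,7-dimethyloct-2-ene-1,7-diol, via 6,7-epoxygeraniol 3 (not isolated)
Conditions: LiAlH4 (2.5 equiv), THF, 0 °C then 50 °C; work-up with H2O, 15% NaOH, H2O
Reagents that add atoms: none
Why: Hydride reduction with LiAlH4 first cleaves the acetate ester and then opens the trisubstituted oxirane by SN2 attack at the less substituted C6, which leaves the hydroxyl on the tertiary C7 and removes the oxirane stereocentre.

Step 3
Reactants: 4 (E)-3,7-dimethyloct-2-ene-1,7-diol
Product: 6 (E)-8-chloro-2,6-dimethyloct-6-en-2-ol, via allylic mesylate 5 (not isolated)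
Conditions: MsCl (1.1 equiv), 2,4,6-collidine, LiCl (3 equiv), DMF, 0 °C
Reagents that add atoms: lithium chloride, [Li+].[Cl-]; methanesulfonyl chloride, CS(=O)(=O)Cl (second chloride source)
Why: Mesylation with in situ SN2 chloride displacement should engage only the primary allylic hydroxyl, because the tertiary hydroxyl is too hindered to be sulfonylated at 0 °C, and the non-ionising conditions keep the E geometry and avoid allylic transposition.

Step 4
Reactants: 6 (E)-8-chloro-2,6-dimethyloct-6-en-2-ol
Product: 8 tris(ammonium) (E)-7-hydroxy-3,7-dimethyloct-2-en-1-yl diphosphate, via tetrabutylammonium diphosphate salt 7 (not isolated)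
Conditions: (Bu4N)3HP2O7 (2 equiv), MeCN, 3 Å molecular sieves, rt; then strong-acid cation-exchange resin (ammonium form), 25 mM NH4HCO3 in 2% iPrOH/H2O; lyophilisation; cellulose chromatography
Reagents that add atoms: tris(tetrabutylammonium) hydrogen diphosphate, CCCC[N+](CCCC)(CCCC)CCCC.CCCC[N+](CCCC)(CCCC)CCCC.CCCC[N+](CCCC)(CCCC)CCCC.OP(=O)([O-])OP(=O)([O-])[O-]; ammonium hydrogencarbonate, [NH4+].OC(=O)[O-]
Why: SN2 displacement of a primary allylic chloride by the diphosphate anion in a dipolar aprotic solvent, followed by cation exchange, is the standard entry to allylic diphosphates and should leave the tertiary alcohol and the E olefin untouched.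

Step 5
Reactants: 9 (2S)-eriodictyol [(2S)-2-(3,4-dihydroxyphenyl)-5,7-dihydroxy-2,3-dihydro-4H-chromen-4-one]; 8 tris(ammonium) (E)-7-hydroxy-3,7-dimethyloct-2-en-1-yl diphosphate
Product: 10 Prokinawan [(2S)-2-(3,4-dihydroxyphenyl)-5,7-dihydroxy-6-[(2E)-7-hydroxy-3,7-dimethyloct-2-en-1-yl]-2,3-dihydro-4H-chromen-4-one]
Conditions: recombinant aromatic prenyltransferase of the soluble ABBA (PT-barrel) class with C6-geranylating activity on 5,7-dihydroxyflavanones (NphB-type, 1–2 mol%), 8 (1.5 equiv, added in portions), 50 mM HEPES pH 7.2, 5 mM MgCl2, 2 mM ascorbic acid, 5% DMSO, argon, 30 °C; EtOAc extraction, reversed-phase chromatography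
Reagents that add atoms: none
Why: The enzyme binds the diphosphate of 8 through magnesium and basic residues, ionises the C1′–O bond to an (E)-allyl cation held in an aromatic-lined tunnel and presents C6 of ring A of 9 to C1′; the resulting arenium ion loses the C6 proton and rearomatises (enzymatic Friedel–Crafts allylation). The closest known reaction type is the C6-geranylation of 5,7-dihydroxyflavanones with geranyl diphosphate by soluble aromatic prenyltransferases of this class, applied here to a donor that differs only by a tertiary hydroxyl at the far end of the chain, where these enzymes tolerate added bulk. No ring is closed and no stereocentre is created: C2 should keep its S configuration because near-neutral pH and 30 °C make opening of ring C to the chalcone slow, and the C2′=C3′ olefin should keep its E geometry because the cation is captured at C1′ without bond rotation. The step needs C6 selectivity over C8, over O-alkylation at O5, O7 and the ring B catechol, and over attack through C3′ of the allyl cation. C6 is the ring A carbon flanked by the free C5 and C7 hydroxyls and the C5 hydroxyl is tied up in a hydrogen bond to the C4 carbonyl; since C8 is electronically similar, the C6/C8 choice rests on the orientation of the flavanone in the pocket, which in this enzyme class places C6 next to C1′. Ascorbic acid and argon should protect the catechol from oxidation, and the excess of 8 compensates for its background hydrolysis.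

## Compound list

1 | geranyl acetate | C/C(=C\COC(C)=O)CCC=C(C)C | starting material
2 | (E)-6,7-epoxygeranyl acetate (racemic oxirane) | C/C(=C\COC(C)=O)CCC1OC1(C)C | intermediate
3 | 6,7-epoxygeraniol (racemic oxirane, not isolated) | C/C(=C\CO)CCC1OC1(C)C | intermediate
4 | (E)-3,7-dimethyloct-2-ene-1,7-diol | C/C(=C\CO)CCCC(C)(C)O | intermediate
5 | (E)-7-hydroxy-3,7-dimethyloct-2-en-1-yl methanesulfonate (not isolated) | C/C(=C\COS(C)(=O)=O)CCCC(C)(C)O | intermediate
6 | (E)-8-chloro-2,6-dimethyloct-6-en-2-ol | C/C(=C\CCl)CCCC(C)(C)O | intermediate
7 | bis(tetrabutylammonium) (E)-7-hydroxy-3,7-dimethyloct-2-en-1-yl hydrogen diphosphate (not isolated) | C/C(=C\COP(=O)([O-])OP(=O)(O)[O-])CCCC(C)(C)O.CCCC[N+](CCCC)(CCCC)CCCC.CCCC[N+](CCCC)(CCCC)CCCC | intermediate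
8 | tris(ammonium) (E)-7-hydroxy-3,7-dimethyloct-2-en-1-yl diphosphate | C/C(=C\COP(=O)([O-])OP(=O)([O-])[O-])CCCC(C)(C)O.[NH4+].[NH4+].[NH4+] | intermediate
9 | (2S)-eriodictyol | O=C1C[C@@H](c2ccc(O)c(O)c2)Oc2cc(O)cc(O)c21 | starting material
10 | Prokinawan | C/C(=C\Cc1c(O)cc2c(c1O)C(=O)C[C@@H](c1ccc(O)c(O)c1)O2)CCCC(C)(C)O | target

## Step count and risks

Total step count: 5. Longest linear sequence: 5 steps (1 → 2 → 4 → 6 → 8 → 10).

Steps most likely to fail:

1. Step 5. What may go wrong:
   - slow turnover with the hydroxylated donor, so that hydrolysis of the diphosphate outruns transfer;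
   - competing alkylation at O7 or C8;
   - intramolecular capture of the allyl cation by the tertiary hydroxyl;
   - slow epimerisation at C2 through reversible opening of ring C in the buffer.

   Fallback (cross-coupling instead of enzymatic alkylation), setting out from 9 and 6 and coming back at 10. Silylation of 9 (TBSCl, imidazole, DMF, 0 °C) should spare the chelated C5 hydroxyl and give (2S)-5-hydroxy-7,3′,4′-tris(tert-butyldimethylsilyloxy)flavanone F1. Iodination ortho to the free C5 hydroxyl (benzyltrimethylammonium dichloroiodate, CaCO3, CH2Cl2/MeOH, rt) should give (2S)-5-hydroxy-6-iodo-7,3′,4′-tris(tert-butyldimethylsilyloxy)flavanone F2. In parallel, chloride 6 with Bu3SnLi (2.2 equiv, THF, −78 °C) should give (E)-2,6-dimethyl-8-(tributylstannyl)oct-6-en-2-ol F3. Stille coupling of F2 and F3 (Pd(PPh3)4, DMF, 90 °C) should form the C6–C1′ bond at the linear terminus and give 7,3′,4′-tris-O-(tert-butyldimethylsilyl)prokinawan F4. Desilylation under mildly acidic fluoride conditions (Et3N·3HF, THF, 0 °C to rt), chosen to avoid base-induced opening of ring C, returns to 10.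

2. Step 4. What may go wrong: elimination or solvolysis of the allylic chloride in competition with displacement, and hydrolysis of the allylic diphosphate during ion exchange and drying.

   Fallback (stepwise P–O bond formation on the intact alcohol, so the C1′–O bond is never broken), setting out from diol 4, bypassing 6, and coming back at 8. Trichloroacetonitrile and bis(triethylammonium) hydrogen phosphate in MeCN at rt should phosphorylate the primary allylic hydroxyl to (E)-7-hydroxy-3,7-dimethyloct-2-en-1-yl dihydrogen phosphate F5 (handled as its triethylammonium salt). F5 is phosphorylated a second time under the same conditions. The diphosphate fraction is separated from mono- and triphosphate by chromatography and exchanged to the ammonium form, which is 8.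

3. Step 2. What may go wrong: incomplete opening of the hindered oxirane at low temperature, or hydroalumination of the allylic alkoxide when the reduction is forced.

   Fallback (direct Markovnikov hydration instead of epoxidation and reduction), setting out from 1 and coming back at 4. Oxymercuration of the distal olefin with Hg(OAc)2 in THF/H2O at rt should give (E)-6-(acetoxymercurio)-7-hydroxy-3,7-dimethyloct-2-en-1-yl acetate F6. Reduction in the same flask with NaBH4 in aqueous NaOH at 0 °C should give (E)-7-hydroxy-3,7-dimethyloct-2-en-1-yl acetate F7. Methanolysis (K2CO3, MeOH, rt) then returns to 4.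

Further compounds
F1 | step 5 | (2S)-5-hydroxy-7,3′,4′-tris(tert-butyldimethylsilyloxy)flavanone | O=C1C[C@@H](c2ccc(O[Si](C)(C)C(C)(C)C)c(O[Si](C)(C)C(C)(C)C)c2)Oc2cc(O[Si](C)(C)C(C)(C)C)cc(O)c21
F2 | step 5 | (2S)-5-hydroxy-6-iodo-7,3′,4′-tris(tert-butyldimethylsilyloxy)flavanone | O=C1C[C@@H](c2ccc(O[Si](C)(C)C(C)(C)C)c(O[Si](C)(C)C(C)(C)C)c2)Oc2cc(O[Si](C)(C)C(C)(C)C)c(I)c(O)c21
F3 | step 5 | (E)-2,6-dimethyl-8-(tributylstannyl)oct-6-en-2-ol | C/C(=C\C[Sn](CCCC)(CCCC)CCCC)CCCC(C)(C)O
F4 | step 5 | 7,3′,4′-tris-O-(tert-butyldimethylsilyl)prokinawan | C/C(=C\Cc1c(O[Si](C)(C)C(C)(C)C)cc2c(c1O)C(=O)C[C@@H](c1ccc(O[Si](C)(C)C(C)(C)C)c(O[Si](C)(C)C(C)(C)C)c1)O2)CCCC(C)(C)O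
F5 | step 4 | (E)-7-hydroxy-3,7-dimethyloct-2-en-1-yl dihydrogen phosphate | C/C(=C\COP(=O)(O)O)CCCC(C)(C)O
F6 | step 2 | (E)-6-(acetoxymercurio)-7-hydroxy-3,7-dimethyloct-2-en-1-yl acetate | C/C(=C\COC(C)=O)CCC([Hg]OC(C)=O)C(C)(C)O
F7 | step 2 | (E)-7-hydroxy-3,7-dimethyloct-2-en-1-yl acetate | C/C(=C\COC(C)=O)CCCC(C)(C)O
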